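The numbers of this flask belong to no real substance; the run is a simulation.

Start from 90.0%: that is as much of the electrophile as the nucleophile can turn into target if every acid set free stays on a second nucleophile.

    electrophile + nucleophile → acid set free + target (k1 = 3.8 L mol⁻¹ s⁻¹, Ea1 = 42.0 kJ mol⁻¹)
    nucleophile + acid set free ⇌ protonated nucleophile, settled at all times (K2 = 49000 L mol⁻¹, ΔH2 = −33.0 kJ mol⁻¹)
    acid set free + free base ⇌ salt of the base (K3 = 23 L mol⁻¹, k3 = 4.3 L mol⁻¹ s⁻¹, Ea3 = 36.0 kJ mol⁻¹, ΔH3 = −38.0 kJ mol⁻¹)
    acid set free → by-product carried off (k4 = 0.0042 s⁻¹, Ea4 = 76.0 kJ mol⁻¹)
    (constants at 5 °C)

in all of them: electrophile 20 mM; nucleophile 1.80 equiv; free base 3.00 equiv (in portions, 4); time 10 min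
- ochre: temperature 5 °C; the portions of free base follow each other after 50 s, the first at the start
- teal: temperature 35 °C; the portions of free base follow each other after 50 s, the first at the start
- red: temperature 20 °C; the portions of free base follow each other after 50 s, the first at the start

* which of these there is most of at the end, counted by the electrophile in it, ochre (target / electrophile)
* which of these there is most of at the end, counted by the electrophile in it, teal (target / electrophile)
* which of these there is most of at the end, counted by the electrophile in it, red (target / electrophile)
* final amount of the leader among these, as a percentage of the electrophile charged, in ochre
* final amount of the leader among these, as a percentage of the electrophile charged, in teal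
* final amount of the leader among these, as a percentage of the electrophile charged, in red

- at 5 °C the constants are as listed, elsewhere as the activation energies and enthalpies make them

**Main step.** Take the first step by itself. The electrophile's half-life in ochre is 0.084 min with the charges as they stand, far shorter than the 10 min of the run, so this step alone carries ochre to the end of the electrophile.

**Add the trap.** Now let the acid set free bind. The constant of the second step times c(nucleophile) is 1800 at the start in ochre, against 1.38 for the free base with its whole charge counted, so the acid goes overwhelmingly onto the nucleophile. Each target then costs two nucleophiles, the nucleophile becomes the limiting reagent, and the target slows near 90.0%.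

**Add the exit.** Now let the fourth step carry acid away. Any acid off the nucleophile, whether carried off, free or on the base, frees one nucleophile, worth half a target. Count the acid debt, twice the electrophile less the nucleophile charged: 4.00 mM of acid must stand off the nucleophile before the electrophile is used up. Electrophile left is then half of the debt unpaid plus the free nucleophile.

**My reckoning.** Balance the first step against half the exit, taking electrophile and bound nucleophile at their values at that slowing point. That puts free acid near 1.15 mM in ochre. Ochre would need 1.59 mM on average to pay by the exit in time, more than that level, so I expect it to stop short, at about 97.3% target. Holding that level, red needs 0.295 mM and teal 0.0647 mM, both below it, so I expect both to finish.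

**The forecast.** It names target as leader in the three flasks and gives 96% for ochre (93% to 98%), 99.8% for red and 100% for teal. It expects the stall to last “until the acid-removal step frees more nucleophile”. My ochre figure stands above its number.

**The result.** Ochre ends at 96.2% target, red at >99.9% and teal at 100%. Ochre held 90.2% at 2.50 min, close to that slowing point. By its end ochre has paid 2.96 mM of its 4.00 mM debt, which leaves 3.8% electrophile. Teal's neighbour with 0.720 equiv of nucleophile owes 25.6 mM and has 14.4 mM carried off at 10.0 min, with free nucleophile at 0%. Half of its unpaid 11.2 mM stands as electrophile, 28% of the charge.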